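A direct plan would join two 3,5-dimethoxyphenyl units through their benzylic carbons to a C11 dihalide (hydrazone umpolung alkylation) and so give 1,13-bis(3,5-dimethoxyphenyl)tridecane A1.
It would then C-methylate both rings to 1,13-bis(3,5-dimethoxy-4-methylphenyl)tridecane A2, brominate the four free ring positions to 1,13-bis(2,6-dibromo-3,5-dimethoxy-4-methylphenyl)tridecane A3, turn the four C–Br into C–OH by Br/Li exchange, borylation and peroxide oxidation to give 2,2'-(tridecane-1,13-diyl)bis(4,6-dimethoxy-5-methylbenzene-1,3-diol) A4, oxidise this to the symmetric 3,3'-(tridecane-1,13-diyl)bis(2-hydroxy-5-methoxy-6-methyl-1,4-benzoquinone) A5 and hydrolyse one of its two methyl ethers.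
Its weakest step would be that final half-hydrolysis: the two vinylogous esters of A5 are equivalent and insulated by thirteen CH2 groups, so the outcome would be statistical, at best half of the material per pass, on the most precious intermediate.
Second would be the fourfold Br/Li exchange–borylation–oxidation: a large excess of t-BuLi on tetrabromide A3, four C–O bonds that must all form, and an air-sensitive tetrol A4, again late.
Third would be the middle of the plan: methylation, bromination, hydroxylation and oxidation would be four steps on the dimer that add no skeletal bond, and each would have to succeed twice per molecule.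
No stereocentre or ring closure would be left to chance (the target is achiral and both rings are bought as benzene rings); the plan would suffer from statistics and late organometallic chemistry, not from selectivity.

**Plan of the new route** (ring A = methoxy ring, ring B = dihydroxy ring)
The retrosynthesis cuts the two ring–CH2 bonds, from chain C1 and C13 to the ring carbons that lie between C–OH and C=O. The chain becomes a C13 dialdehyde equivalent and both rings come from one finished monomer, 5-hydroxy-2-methoxy-3-methyl-1,4-benzoquinone.
Enabling feature: in this monomer that ring carbon is a C–H flanked by an enolic C–OH and a C=O, the α-carbon of an enolised 1,2,4-tricarbonyl (a vinylogous carboxylic acid). It condenses with an aldehyde, and a Hantzsch ester reduces the alkylidene to the C-alkylated hydroxyquinone.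
Order of the rings: the oxygen pattern is completed on the chain-free C8 quinone. One copy is joined to the free aldehyde end of 13,13-dimethoxytridecanal and demethylated to completion while it is the only ring present (it becomes ring B). The second copy is joined last to the unmasked aldehyde (ring A).
The weak steps no longer arise: the rings are told apart by the order of events, not by statistics; no organolithium, bromination or borylation touches a chain-bearing intermediate; no ring oxygen is introduced after the chain; the last step runs at room temperature without protecting groups.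

Key step: step 8

Remark: the target has no stereocentre; the exocyclic C=C geometry of the two alkylidene-trione intermediates is undefined and is lost on reduction; 3-methoxy-2-methylphenol and (Z)-docos-13-en-1-ol are taken to be purchasable.

Step 1
Reactants: 1 3-methoxy-2-methylphenol
Product: 2 2-methoxy-3-methyl-1,4-benzoquinone
Conditions: (KSO3)2NO (2.3 equiv), aq KH2PO4, acetone–H2O, 0 °C → rt
Reagents that add atoms: potassium nitrosodisulfonate (Fremy's salt), [K+].[K+].[O]N(S(=O)(=O)[O-])S(=O)(=O)[O-]
Why: Teuber oxidation of a phenol with a free para position: the nitroxyl radical forms the phenoxyl radical and a second equivalent delivers oxygen at C4 (para to OH, ortho to OMe), so the p-quinone should form with OMe and C-methyl untouched on adjacent carbons.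

Step 2
Reactants: 2 2-methoxy-3-methyl-1,4-benzoquinone
Product: 3 5-methoxy-6-methylbenzene-1,2,4-triyl triacetate
Conditions: Ac2O, conc. H2SO4 (cat.), rt → 40 °C; ice–water
Reagents that add atoms: acetic anhydride, CC(=O)OC(C)=O
Why: Thiele–Winter acetoxylation: the acid-activated quinone takes acetate by conjugate addition at C5, the β-carbon of the C1 carbonyl, which is the more electrophilic one because the C4 carbonyl is deactivated as a vinylogous ester of the C2 methoxy group (methoxy-p-benzoquinones are acetoxylated para to OMe); enolisation and acetylation trap the adduct as the triacetate.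

Step 3
Reactants: 3 5-methoxy-6-methylbenzene-1,2,4-triyl triacetate
Product: 5 5-hydroxy-2-methoxy-3-methyl-1,4-benzoquinone, via 5-methoxy-6-methylbenzene-1,2,4-triol 4 (not isolated)
Conditions: conc. HCl (cat.), MeOH, reflux, N2; evaporate; FeCl3·6H2O (2.2 equiv), H2O, 0 °C → rt
Reagents that add atoms: none
Why: Acid-catalysed transesterification frees the three phenols and FeCl3 oxidises the 1,2,4-triol to the 2-hydroxy-1,4-benzoquinone tautomer, which leaves C6–H between C5–OH and C1=O and the methoxy group next to the C-methyl.

Step 4
Reactants: 6 (Z)-docos-13-en-1-ol (erucyl alcohol)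
Product: 9 13,13-dimethoxytridecan-1-ol, via ozonide 7 (not isolated), via 13-hydroxytridecanal 8 (not isolated)
Conditions: O3, CH2Cl2, −78 °C; PPh3 (1.1 equiv), −78 °C → rt; then MeOH, HC(OMe)3 (3 equiv), p-TsOH·H2O (5 mol %), rt; NaHCO3; chromatography
Reagents that add atoms: methanol, CO (for the intermediates only: ozone, [O-][O+]=O)
Why: Criegee ozonolysis of the only C=C (C13=C14) and phosphine reduction of the ozonide give the C13 ω-hydroxy aldehyde and nonanal, and acid-catalysed acetalisation with orthoformate as water scavenger masks the aldehyde, so the two chain ends are differentiated by the starting material and not by statistics.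

Step 5
Reactants: 9 13,13-dimethoxytridecan-1-ol
Product: 10 13,13-dimethoxytridecanal
Conditions: (COCl)2 (1.3 equiv), DMSO (2.6 equiv), CH2Cl2, −78 °C; Et3N (5 equiv), −78 → 0 °C
Reagents that add atoms: none
Why: Swern oxidation takes the primary alcohol to the aldehyde under basic, anhydrous conditions that cannot over-oxidise and leave the dimethyl acetal intact.

Step 6
Reactants: 5 5-hydroxy-2-methoxy-3-methyl-1,4-benzoquinone; 10 13,13-dimethoxytridecanal
Product: 12 3-(13,13-dimethoxytridecyl)-2-hydroxy-5-methoxy-6-methyl-1,4-benzoquinone, via alkylidene-trione 11 (not isolated)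
Conditions: 10 (1.2 equiv), L-proline (20 mol %), diethyl 2,6-dimethyl-1,4-dihydropyridine-3,5-dicarboxylate (Hantzsch ester, 1.2 equiv), 4 Å MS, CH2Cl2, rt
Reagents that add atoms: none
Why: Organocatalytic reductive alkylation (Knoevenagel condensation, then hydride transfer): C6–H of 5, the only ring C–H, condenses with the free aldehyde of 10 to alkylidene-trione 11, which the dihydropyridine should reduce at the exocyclic carbon before a second quinone can add, while the acetal end stays masked under the weakly acidic, water-poor conditions.

Step 7
Reactants: 12 3-(13,13-dimethoxytridecyl)-2-hydroxy-5-methoxy-6-methyl-1,4-benzoquinone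
Product: 14 13-(2,5-dihydroxy-4-methyl-3,6-dioxocyclohexa-1,4-dien-1-yl)tridecanal, via dihydroxyquinone acetal 13 (not isolated)
Conditions: 1 M aq NaOH (10 equiv), dioxane, 75 °C, N2, to full conversion; 0 °C, 2 M HCl to pH 1, THF, rt; product used promptly
Reagents that add atoms: sodium hydroxide, [Na+].[OH-]; water, O
Why: Hydroxide adds to the methoxy-bearing ring carbon and expels methoxide (addition–elimination on a vinylogous ester), here run to completion because this is the only methyl ether in the molecule and the acetal is inert to base; acidification then hydrolyses the acetal through its oxocarbenium ion to the aldehyde, which cannot condense with its own ring because that ring has no C–H.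

Step 8
Reactants: 14 13-(2,5-dihydroxy-4-methyl-3,6-dioxocyclohexa-1,4-dien-1-yl)tridecanal; 5 5-hydroxy-2-methoxy-3-methyl-1,4-benzoquinone
Product: 16 2,5-dihydroxy-3-[13-(2-hydroxy-5-methoxy-6-methyl-1,4-benzoquinon-3-yl)tridecyl]-6-methyl-1,4-benzoquinone (target, achiral), via alkylidene-trione 15 (not isolated)
Conditions: 5 (1.2 equiv), L-proline (20 mol %), Hantzsch ester (1.5 equiv), CH2Cl2–THF, rt, Ar; oxalic-acid-treated SiO2
Reagents that add atoms: none
Why: L-Proline condenses with the aldehyde of 14 to an iminium ion that is attacked by C6 of 5, the only ring C–H and the α-carbon of an enolised 1,2,4-tricarbonyl; loss of proline gives alkylidene-trione 15, whose exocyclic carbon takes a hydride from the Hantzsch ester and re-forms the hydroxyquinone (Knoevenagel condensation followed by conjugate transfer hydrogenation). The closest known reaction type is the three-component organocatalytic reductive alkylation of 2-hydroxy-1,4-naphthoquinone and of 2,5-dihydroxy-1,4-benzoquinone with aliphatic aldehydes. No ring is closed and no stereocentre is formed; the alkene geometry of 15 is erased on reduction. The step needs C- over O-alkylation, mono- over bis-addition and an inert ring B: O-adducts are hemiacetals that revert, the Hantzsch ester is present from the start so that 15 should be reduced before a second molecule of 5 adds, and ring B of 14 has no C–H and cannot condense. Both hydroxyquinones are present as electron-rich, weakly oxidising enol(ate)s, so the dihydropyridine should not reduce them and proline should not displace the methoxy group.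

**Compound list**
1 | 3-methoxy-2-methylphenol | COc1cccc(O)c1C | starting material
2 | 2-methoxy-3-methyl-1,4-benzoquinone | COC1=C(C)C(=O)C=CC1=O | intermediate
3 | 5-methoxy-6-methylbenzene-1,2,4-triyl triacetate | CC(=O)Oc1cc(OC(C)=O)c(OC(C)=O)c(C)c1OC | intermediate
4 | 5-methoxy-6-methylbenzene-1,2,4-triol | COc1c(C)c(O)c(O)cc1O | intermediate
5 | 5-hydroxy-2-methoxy-3-methyl-1,4-benzoquinone | COC1=C(C)C(=O)C(O)=CC1=O | intermediate
6 | (Z)-docos-13-en-1-ol (erucyl alcohol) | CCCCCCCC/C=C\CCCCCCCCCCCCO | starting material
7 | 12-(5-octyl-1,2,4-trioxolan-3-yl)dodecan-1-ol (ozonide) | CCCCCCCCC1OOC(CCCCCCCCCCCCO)O1 | intermediate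
8 | 13-hydroxytridecanal | OCCCCCCCCCCCCC=O | intermediate
9 | 13,13-dimethoxytridecan-1-ol | COC(CCCCCCCCCCCCO)OC | intermediate
10 | 13,13-dimethoxytridecanal | COC(CCCCCCCCCCCC=O)OC | intermediate
11 | 3-(13,13-dimethoxytridecylidene)-5-methoxy-6-methylcyclohex-5-ene-1,2,4-trione (E/Z undefined) | COC1=C(C)C(=O)C(=O)C(=CCCCCCCCCCCCC(OC)OC)C1=O | intermediate
12 | 3-(13,13-dimethoxytridecyl)-2-hydroxy-5-methoxy-6-methyl-1,4-benzoquinone | COC1=C(C)C(=O)C(O)=C(CCCCCCCCCCCCC(OC)OC)C1=O | intermediate
13 | 3-(13,13-dimethoxytridecyl)-2,5-dihydroxy-6-methyl-1,4-benzoquinone | OC1=C(C)C(=O)C(O)=C(CCCCCCCCCCCCC(OC)OC)C1=O | intermediate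
14 | 13-(2,5-dihydroxy-4-methyl-3,6-dioxocyclohexa-1,4-dien-1-yl)tridecanal | OC1=C(C)C(=O)C(O)=C(CCCCCCCCCCCCC=O)C1=O | intermediate
15 | 3-[13-(2,5-dihydroxy-4-methyl-3,6-dioxocyclohexa-1,4-dien-1-yl)tridecylidene]-5-methoxy-6-methylcyclohex-5-ene-1,2,4-trione (E/Z undefined) | COC1=C(C)C(=O)C(=O)C(=CCCCCCCCCCCCCC2=C(O)C(=O)C(C)=C(O)C2=O)C1=O | intermediate
16 | 2,5-dihydroxy-3-[13-(2-hydroxy-5-methoxy-6-methyl-1,4-benzoquinon-3-yl)tridecyl]-6-methyl-1,4-benzoquinone | COC1=C(C)C(=O)C(O)=C(CCCCCCCCCCCCCC2=C(O)C(=O)C(C)=C(O)C2=O)C1=O | target

**Count and risks**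
Total steps: 8. Longest linear sequence: 6 steps (1, 2, 3, 6, 7, 8); steps 4 and 5 form the chain branch.

Most likely to fail, step 8: the condensation may stall because the acidic dihydroxyquinone end of 14 ties up the amine catalyst, or a second molecule of 5 may add to alkylidene 15 before hydride transfer. The fallback makes both ring–chain bonds by radical decarboxylation instead of polar condensation. It sets out from 5. AgNO3 (cat.) and (NH4)2S2O8 in MeCN–H2O at 70 °C with 15-hydroxypentadecanoic acid would alkylate C6 with the decarboxylated primary radical to give 2-hydroxy-3-(14-hydroxytetradecyl)-5-methoxy-6-methyl-1,4-benzoquinone F1. CrO3–H2SO4 in acetone (Jones oxidation) would give 14-(2-hydroxy-5-methoxy-4-methyl-3,6-dioxocyclohexa-1,4-dien-1-yl)tetradecanoic acid F2. 1 M NaOH in dioxane at 75 °C would cleave the methyl ether to 14-(2,5-dihydroxy-4-methyl-3,6-dioxocyclohexa-1,4-dien-1-yl)tetradecanoic acid F3. A second AgNO3/(NH4)2S2O8 decarboxylation of F3 in the presence of excess 5 would form the second ring–chain bond and come back to the route at 16.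

Second, step 7: the hydroxyquinone dianion may degrade in hot alkali (oxidative ring cleavage by traces of O2, ring contraction), or the aldehyde may self-condense if the acetal is lost before the base is neutralised. The fallback demethylates the monomer instead of the chain-bearing intermediate. It sets out from 12 and uses a second portion of 5. 5 with 1 M NaOH at 75 °C under N2 would give 2,5-dihydroxy-3-methyl-1,4-benzoquinone F4. Separately, 12 would be deprotected with AcOH–H2O–THF at rt, which spares the methyl ether, to 13-(2-hydroxy-5-methoxy-4-methyl-3,6-dioxocyclohexa-1,4-dien-1-yl)tridecanal F5. Reductive alkylation of F4 (its only C–H is C6) with F5 under the conditions of step 8 would come back to the route at 16.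

Third, step 2: acetate may add with poor regioselectivity (at C6, para to the C-methyl, instead of C5), or the acid may cleave the enol ether. The fallback places the oxygens by phenol-directed aromatic substitution before any quinone exists. It sets out from 1. MgCl2, Et3N and (CH2O)n in MeCN at reflux would formylate the only free ortho position to give 2-hydroxy-4-methoxy-3-methylbenzaldehyde F6. Elbs persulfate oxidation (K2S2O8, aq NaOH, then aq HCl) would introduce OH para to the phenol to give 2,5-dihydroxy-4-methoxy-3-methylbenzaldehyde F7. Dakin oxidation (H2O2, aq NaOH, N2) would turn CHO into OH and come back to the route at triol 4, which is oxidised by FeCl3 to 5 as in step 3.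

**Further compounds**
F1 | step 8 | 2-hydroxy-3-(14-hydroxytetradecyl)-5-methoxy-6-methyl-1,4-benzoquinone | COC1=C(C)C(=O)C(O)=C(CCCCCCCCCCCCCCO)C1=O
F2 | step 8 | 14-(2-hydroxy-5-methoxy-4-methyl-3,6-dioxocyclohexa-1,4-dien-1-yl)tetradecanoic acid | COC1=C(C)C(=O)C(O)=C(CCCCCCCCCCCCCC(=O)O)C1=O
F3 | step 8 | 14-(2,5-dihydroxy-4-methyl-3,6-dioxocyclohexa-1,4-dien-1-yl)tetradecanoic acid | OC1=C(C)C(=O)C(O)=C(CCCCCCCCCCCCCC(=O)O)C1=O
F4 | step 7 | 2,5-dihydroxy-3-methyl-1,4-benzoquinone | OC1=C(C)C(=O)C(O)=CC1=O
F5 | step 7 | 13-(2-hydroxy-5-methoxy-4-methyl-3,6-dioxocyclohexa-1,4-dien-1-yl)tridecanal | COC1=C(C)C(=O)C(O)=C(CCCCCCCCCCCCC=O)C1=O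
F6 | step 2 | 2-hydroxy-4-methoxy-3-methylbenzaldehyde | COc1ccc(C=O)c(O)c1C
F7 | step 2 | 2,5-dihydroxy-4-methoxy-3-methylbenzaldehyde | COc1c(O)cc(C=O)c(O)c1C
A1 | direct plan | 1,13-bis(3,5-dimethoxyphenyl)tridecane | COc1cc(CCCCCCCCCCCCCc2cc(OC)cc(OC)c2)cc(OC)c1
A2 | direct plan | 1,13-bis(3,5-dimethoxy-4-methylphenyl)tridecane | COc1cc(CCCCCCCCCCCCCc2cc(OC)c(C)c(OC)c2)cc(OC)c1C
A3 | direct plan | 1,13-bis(2,6-dibromo-3,5-dimethoxy-4-methylphenyl)tridecane | COc1c(C)c(OC)c(Br)c(CCCCCCCCCCCCCc2c(Br)c(OC)c(C)c(OC)c2Br)c1Br
A4 | direct plan | 2,2'-(tridecane-1,13-diyl)bis(4,6-dimethoxy-5-methylbenzene-1,3-diol) | COc1c(C)c(OC)c(O)c(CCCCCCCCCCCCCc2c(O)c(OC)c(C)c(OC)c2O)c1O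
A5 | direct plan | 3,3'-(tridecane-1,13-diyl)bis(2-hydroxy-5-methoxy-6-methyl-1,4-benzoquinone) | COC1=C(C)C(=O)C(O)=C(CCCCCCCCCCCCCC2=C(O)C(=O)C(C)=C(OC)C2=O)C1=O
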